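Remark: ring positions are numbered as in 1H-isochromene (C1, O2, C3, C4, C4a, C5, C6, C7, C8, C8a); primed locants refer to the heptenyl side chain.

The cyclohexenone ring is cut across C6–C7 and C4a–C8a into two three-carbon units: a 1,3-bis(phenylsulfanyl)allyl linchpin (C4a–C5–C6), acyl-anion equivalent at C6 and β-vinyl-anion equivalent at C4a, and a cis-epoxy methyl ketone (C7, C8, C8a, C1) from a Sharpless epoxide. In one flask the allyl anion adds to the C7 ketone and, after a second deprotonation, opens the epoxide at C8a, closing the carbocycle and setting C7, C8 and C8a. The step exploits the 1,3-relation of the C6 carbonyl and C4a in the enone, matched by C7 and C8a flanking the C8 carbinol. Thiophilic unmasking, Sonogashira coupling and 6-endo oxa-Michael closure of the pyran ring finish the route.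

Key step: step 9

Step 1
Reactants: 1 (Z)-but-2-ene-1,4-diol
Product: 2 (Z)-4-{[tert-butyl(diphenyl)silyl]oxy}but-2-en-1-ol
Conditions: NaH (1 equiv), THF, 0 °C; t-BuPh2SiCl (1 equiv); diol in excess
Reagents that add atoms: tert-butyl(chloro)diphenylsilane CC(C)(C)[Si](Cl)(c1ccccc1)c1ccccc1
Why: Silyl ether formation through the monosodium alkoxide of the symmetric diol, used in excess, should give the mono-ether; no stereocenter is formed.

Step 2
Reactants: 2 (Z)-4-{[tert-butyl(diphenyl)silyl]oxy}but-2-en-1-ol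
Product: 3 [(2S,3R)-3-({[tert-butyl(diphenyl)silyl]oxy}methyl)oxiran-2-yl]methanol
Conditions: Ti(OiPr)4 (cat.), L-(+)-diethyl tartrate (cat.), t-BuOOH, 4 Å molecular sieves, CH2Cl2, −20 °C
Reagents that add atoms: tert-butyl hydroperoxide CC(C)(C)OO
Why: Sharpless asymmetric epoxidation of the Z-allylic alcohol; L-(+)-diethyl tartrate directs oxygen to the face that gives the (2S,3R) cis-epoxy alcohol, which fixes the later C8 (retained) and C8a (inverted in step 9) centres.

Step 3
Reactants: 3 [(2S,3R)-3-({[tert-butyl(diphenyl)silyl]oxy}methyl)oxiran-2-yl]methanol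
Product: 4 (2R,3R)-3-({[tert-butyl(diphenyl)silyl]oxy}methyl)oxirane-2-carbaldehyde
Conditions: Dess–Martin periodinane, NaHCO3, CH2Cl2, 0 °C
Reagents that add atoms: none
Why: Dess–Martin oxidation of the primary alcohol under buffered conditions should leave the cis-epoxide and the silyl ether untouched.

Step 4
Reactants: 4 (2R,3R)-3-({[tert-butyl(diphenyl)silyl]oxy}methyl)oxirane-2-carbaldehyde
Product: 5 1-[(2S,3R)-3-({[tert-butyl(diphenyl)silyl]oxy}methyl)oxiran-2-yl]ethan-1-ol (both carbinol epimers)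
Conditions: MeMgBr, THF, −78 °C
Reagents that add atoms: methylmagnesium bromide C[Mg]Br
Why: Grignard addition to the aldehyde; the new carbinol centre is inconsequential because it is oxidised in step 5.

Step 5
Reactants: 5 1-[(2S,3R)-3-({[tert-butyl(diphenyl)silyl]oxy}methyl)oxiran-2-yl]ethan-1-ol
Product: 6 1-[(2R,3R)-3-({[tert-butyl(diphenyl)silyl]oxy}methyl)oxiran-2-yl]ethan-1-one (cis-epoxy ketone)
Conditions: Dess–Martin periodinane, NaHCO3, CH2Cl2, 0 °C → rt
Reagents that add atoms: none
Why: Dess–Martin oxidation of the secondary alcohol should give the methyl ketone without opening or epimerising the cis-epoxide.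

Step 6
Reactants: 7 3-(trimethylsilyl)prop-2-ynal; 8 (triphenylphosphoranylidene)acetaldehyde
Product: 9 (E)-5-(trimethylsilyl)pent-2-en-4-ynal
Conditions: CH2Cl2, rt
Reagents that add atoms: none
Why: Wittig olefination with the stabilised formylmethylene ylide should give the E-enal.

Step 7
Reactants: 9 (E)-5-(trimethylsilyl)pent-2-en-4-ynal
Product: 10 1,1,3-tris(phenylsulfanyl)-5-(trimethylsilyl)pent-4-yne (racemic)
Conditions: PhSH (3.3 equiv), Et3N (cat.), CH2Cl2, 0 °C; then BF3·OEt2 (cat.), 0 °C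
Reagents that add atoms: thiophenol Sc1ccccc1
Why: Base-catalysed thia-Michael addition at the β-carbon followed by BF3-catalysed dithioacetalisation of the aldehyde, the silyl cap shielding the alkyne terminus from 1,6-addition; the new centre is racemic and is destroyed later.

Step 8
Reactants: 10 1,1,3-tris(phenylsulfanyl)-5-(trimethylsilyl)pent-4-yne
Product: 11 (E)-1,3-bis(phenylsulfanyl)-5-(trimethylsilyl)pent-1-en-4-yne (racemic)
Conditions: (CuOTf)2·C6H6, i-Pr2NEt, THF–benzene, rt
Reagents that add atoms: none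
Why: Copper-triflate-promoted loss of one thiophenoxide from the dithioacetal followed by deprotonation (Cohen vinyl sulfide synthesis) should give the 1,3-bis(arylthio)propene.

Step 9
Reactants: 11 (E)-1,3-bis(phenylsulfanyl)-5-(trimethylsilyl)pent-1-en-4-yne; 6 1-[(2R,3R)-3-({[tert-butyl(diphenyl)silyl]oxy}methyl)oxiran-2-yl]ethan-1-one
Product: 13 (1S,5S,6R)-5-({[tert-butyl(diphenyl)silyl]oxy}methyl)-1-methyl-2,4-bis(phenylsulfanyl)-4-[(trimethylsilyl)ethynyl]cyclohex-2-ene-1,6-diol (both C4 epimers), via lithium alkoxide adduct 12 (not isolated)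
Conditions: LiN(i-Pr)2 (1.05 equiv), THF, −78 °C; 6, −78 °C; then LiN(i-Pr)2 (1.1 equiv), DMPU, −78 → 0 °C; aq NH4Cl
Reagents that add atoms: none
Why: Deprotonation of 11 gives a sulfur-stabilised allyl anion that adds through its less substituted terminus (C6) to the ketone of 6, forming C6–C7 (carbonyl addition of a 1,3-bis(alkylthio)allyllithium, the Corey reagent type); a second deprotonation at the doubly activated C6–H regenerates the allyl anion, whose other terminus (C4a) opens the epoxide at C8a (intramolecular alkylation of a thioallyl anion by an epoxide). The carbocycle closes by 6-endo epoxide opening (both oxirane carbons end in the ring); the competing 5-exo attack at C8 should be disfavoured because C8 is neopentyl-like, next to the fully substituted alkoxide carbon C7. C7 is set by chelation control: lithium bridges the carbonyl and oxirane oxygens and the anion enters from the face away from C8a, which gives the 7S carbinol trans to the C8 oxygen. C8 keeps the configuration of the Sharpless epoxide and C8a is inverted in the SN2 opening, so the cis-epoxide delivers the 8R,8aS pair; the centres at C6 and C4a are removed in step 10. The step needs terminus selectivity in the first addition (C6 rather than the sulfur- and alkynyl-substituted C4a, secured by sterics and by the silyl group blocking the alkyne end) and regioselective closure, secured because C4a-to-C8a is the only strain-free intramolecular alkylation.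

Step 10
Reactants: 13 (1S,5S,6R)-5-({[tert-butyl(diphenyl)silyl]oxy}methyl)-1-methyl-2,4-bis(phenylsulfanyl)-4-[(trimethylsilyl)ethynyl]cyclohex-2-ene-1,6-diol
Product: 14 (4S,5R,6S)-4-({[tert-butyl(diphenyl)silyl]oxy}methyl)-5,6-dihydroxy-6-methyl-3-[(trimethylsilyl)ethynyl]cyclohex-2-en-1-one
Conditions: HgCl2, CaCO3, MeCN–H2O (4:1), 40 °C
Reagents that add atoms: water O
Why: Thiophilic hydrolysis of the 1,3-bis(arylthio)propene unit (Corey unmasking): HgCl2 ionises the tertiary allylic sulfide at C4a, water adds at the sulfur-bearing terminus C6 and loss of the second thiol gives the C6 ketone conjugated with C4a=C5, both C4a epimers converging.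

Step 11
Reactants: 14 (4S,5R,6S)-4-({[tert-butyl(diphenyl)silyl]oxy}methyl)-5,6-dihydroxy-6-methyl-3-[(trimethylsilyl)ethynyl]cyclohex-2-en-1-one
Product: 15 (4S,5R,6S)-4-({[tert-butyl(diphenyl)silyl]oxy}methyl)-3-ethynyl-5,6-dihydroxy-6-methylcyclohex-2-en-1-one
Conditions: Bu4NF (1.05 equiv), AcOH (1.05 equiv), THF, −20 °C, short reaction time
Reagents that add atoms: none
Why: Fluoride-induced protodesilylation of the alkynylsilane, buffered and run cold so that the much more robust primary tert-butyldiphenylsilyl ether should survive.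

Step 12
Reactants: 16 L-isoleucine
Product: 17 (2S,3S)-2-hydroxy-3-methylpentanoic acid
Conditions: NaNO2, 1 M H2SO4, 0 °C → rt
Reagents that add atoms: water O
Why: Diazotisation of the α-amino acid with double inversion through the α-lactone (net retention) gives the α-hydroxy acid that supplies C4′ (S) and C5′ (S) from the chiral pool.

Step 13
Reactants: 17 (2S,3S)-2-hydroxy-3-methylpentanoic acid
Product: 18 (2S,3S)-2-hydroxy-N-methoxy-N,3-dimethylpentanamide
Conditions: MeNHOMe·HCl, EDC·HCl, HOBt, N-methylmorpholine, CH2Cl2, 0 °C → rt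
Reagents that add atoms: N,O-dimethylhydroxylamine hydrochloride Cl.CNOC
Why: Carbodiimide-mediated amide coupling to the Weinreb amide; the hindered secondary alcohol should not be acylated competitively.

Step 14
Reactants: 18 (2S,3S)-2-hydroxy-N-methoxy-N,3-dimethylpentanamide; 19 (E)-1,2-bis(tributylstannyl)ethene
Product: 20 (4S,5S,E)-4-hydroxy-5-methyl-1-(tributylstannyl)hept-1-en-3-one
Conditions: 18, i-PrMgCl (1 equiv), THF, −20 °C; then (E)-Bu3SnCH=CHLi (from 19, n-BuLi, THF, −78 °C), −78 → −20 °C; aq NH4Cl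
Reagents that add atoms: none
Why: Weinreb ketone synthesis with the alkenyllithium from tin–lithium exchange of 19, the hydroxyl being masked first as its magnesium alkoxide; the chelated tetrahedral intermediate prevents over-addition and the E-geometry is retained.

Step 15
Reactants: 20 (4S,5S,E)-4-hydroxy-5-methyl-1-(tributylstannyl)hept-1-en-3-one
Product: 21 (3R,4S,5S,E)-3,5-dimethyl-1-(tributylstannyl)hept-1-ene-3,4-diol
Conditions: MeMgBr (3 equiv), CH2Cl2–Et2O, −78 °C
Reagents that add atoms: methylmagnesium bromide C[Mg]Br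
Why: Chelation-controlled 1,2-addition of the Grignard reagent to the α-alkoxido enone (Cram chelate): magnesium bridges the alkoxide and carbonyl oxygens and methyl enters from the face opposite the sec-butyl group, setting 3′R.

Step 16
Reactants: 21 (3R,4S,5S,E)-3,5-dimethyl-1-(tributylstannyl)hept-1-ene-3,4-diol
Product: 22 (3R,4S,5S,E)-1-iodo-3,5-dimethylhept-1-ene-3,4-diol
Conditions: I2, CH2Cl2, 0 °C
Reagents that add atoms: iodine II
Why: Iododestannylation of the vinylstannane, which proceeds with retention of the E-geometry.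

Step 17
Reactants: 15 (4S,5R,6S)-4-({[tert-butyl(diphenyl)silyl]oxy}methyl)-3-ethynyl-5,6-dihydroxy-6-methylcyclohex-2-en-1-one; 22 (3R,4S,5S,E)-1-iodo-3,5-dimethylhept-1-ene-3,4-diol
Product: 23 (4S,5R,6S)-4-({[tert-butyl(diphenyl)silyl]oxy}methyl)-3-[(3E,5R,6S,7S)-5,6-dihydroxy-5,7-dimethylnon-3-en-1-yn-1-yl]-5,6-dihydroxy-6-methylcyclohex-2-en-1-one
Conditions: Pd(PPh3)2Cl2 (cat.), CuI (cat.), Et3N, THF, rt
Reagents that add atoms: none
Why: Sonogashira coupling of the terminal alkyne with the vinyl iodide, with retention of the E-geometry and tolerance of the free hydroxyls.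

Step 18
Reactants: 23 (4S,5R,6S)-4-({[tert-butyl(diphenyl)silyl]oxy}methyl)-3-[(3E,5R,6S,7S)-5,6-dihydroxy-5,7-dimethylnon-3-en-1-yn-1-yl]-5,6-dihydroxy-6-methylcyclohex-2-en-1-one
Product: 25 (7S,8R,8aS)-3-[(1E,3R,4S,5S)-3,4-dihydroxy-3,5-dimethylhept-1-en-1-yl]-7,8-dihydroxy-7-methyl-1,7,8,8a-tetrahydro-6H-isochromen-6-one (target), via primary alcohol 24 (not isolated)
Conditions: Bu4NF, THF, 0 °C → rt
Reagents that add atoms: none
Why: Fluoride cleaves the silyl ether and the C1 alkoxide adds to C3, the δ-carbon of the dienynone, in a 6-endo-dig oxa-Michael addition that closes the pyran ring and gives the dienol ether after protonation at C4; 5-exo attack at C4 would be anti-Michael, and closure by the C8 hydroxyl would need a bridgehead alkene.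

Compound list
1 | (Z)-but-2-ene-1,4-diol | OC/C=C\CO | starting material
2 | (Z)-4-{[tert-butyl(diphenyl)silyl]oxy}but-2-en-1-ol | OC/C=C\CO[Si](c1ccccc1)(c1ccccc1)C(C)(C)C | intermediate
3 | [(2S,3R)-3-({[tert-butyl(diphenyl)silyl]oxy}methyl)oxiran-2-yl]methanol | OC[C@@H]1O[C@@H]1CO[Si](c1ccccc1)(c1ccccc1)C(C)(C)C | intermediate
4 | (2R,3R)-3-({[tert-butyl(diphenyl)silyl]oxy}methyl)oxirane-2-carbaldehyde | O=C[C@@H]1O[C@@H]1CO[Si](c1ccccc1)(c1ccccc1)C(C)(C)C | intermediate
5 | 1-[(2S,3R)-3-({[tert-butyl(diphenyl)silyl]oxy}methyl)oxiran-2-yl]ethan-1-ol, both carbinol epimers | CC(O)[C@@H]1O[C@@H]1CO[Si](c1ccccc1)(c1ccccc1)C(C)(C)C | intermediate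
6 | 1-[(2R,3R)-3-({[tert-butyl(diphenyl)silyl]oxy}methyl)oxiran-2-yl]ethan-1-one | CC(=O)[C@@H]1O[C@@H]1CO[Si](c1ccccc1)(c1ccccc1)C(C)(C)C | intermediate
7 | 3-(trimethylsilyl)prop-2-ynal | C[Si](C)(C)C#CC=O | starting material
8 | (triphenylphosphoranylidene)acetaldehyde | O=CC=P(c1ccccc1)(c1ccccc1)c1ccccc1 | starting material
9 | (E)-5-(trimethylsilyl)pent-2-en-4-ynal | C[Si](C)(C)C#C/C=C/C=O | intermediate
10 | 1,1,3-tris(phenylsulfanyl)-5-(trimethylsilyl)pent-4-yne, racemic | C[Si](C)(C)C#CC(Sc1ccccc1)CC(Sc1ccccc1)Sc1ccccc1 | intermediate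
11 | (E)-1,3-bis(phenylsulfanyl)-5-(trimethylsilyl)pent-1-en-4-yne, racemic | C[Si](C)(C)C#CC(Sc1ccccc1)/C=C/Sc1ccccc1 | intermediate
12 | (2S)-2-[(2R,3R)-3-({[tert-butyl(diphenyl)silyl]oxy}methyl)oxiran-2-yl]-3,5-bis(phenylsulfanyl)-7-(trimethylsilyl)hept-4-en-6-yn-2-ol, present as its lithium alkoxide (C3 epimers, alkene isomers) | C[Si](C)(C)C#CC(Sc1ccccc1)=CC(Sc1ccccc1)[C@@](C)(O)[C@@H]1O[C@@H]1CO[Si](c1ccccc1)(c1ccccc1)C(C)(C)C | intermediate
13 | (1S,5S,6R)-5-({[tert-butyl(diphenyl)silyl]oxy}methyl)-1-methyl-2,4-bis(phenylsulfanyl)-4-[(trimethylsilyl)ethynyl]cyclohex-2-ene-1,6-diol, both C4 epimers | C[Si](C)(C)C#CC1(Sc2ccccc2)C=C(Sc2ccccc2)[C@@](C)(O)[C@H](O)[C@@H]1CO[Si](c1ccccc1)(c1ccccc1)C(C)(C)C | intermediate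
14 | (4S,5R,6S)-4-({[tert-butyl(diphenyl)silyl]oxy}methyl)-5,6-dihydroxy-6-methyl-3-[(trimethylsilyl)ethynyl]cyclohex-2-en-1-one | C[Si](C)(C)C#CC1=CC(=O)[C@@](C)(O)[C@H](O)[C@@H]1CO[Si](c1ccccc1)(c1ccccc1)C(C)(C)C | intermediate
15 | (4S,5R,6S)-4-({[tert-butyl(diphenyl)silyl]oxy}methyl)-3-ethynyl-5,6-dihydroxy-6-methylcyclohex-2-en-1-one | C#CC1=CC(=O)[C@@](C)(O)[C@H](O)[C@@H]1CO[Si](c1ccccc1)(c1ccccc1)C(C)(C)C | intermediate
16 | L-isoleucine, (2S,3S)-2-amino-3-methylpentanoic acid | CC[C@H](C)[C@H](N)C(=O)O | starting material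
17 | (2S,3S)-2-hydroxy-3-methylpentanoic acid | CC[C@H](C)[C@H](O)C(=O)O | intermediate
18 | (2S,3S)-2-hydroxy-N-methoxy-N,3-dimethylpentanamide | CC[C@H](C)[C@H](O)C(=O)N(C)OC | intermediate
19 | (E)-1,2-bis(tributylstannyl)ethene | CCCC[Sn](CCCC)(CCCC)/C=C/[Sn](CCCC)(CCCC)CCCC | starting material
20 | (4S,5S,E)-4-hydroxy-5-methyl-1-(tributylstannyl)hept-1-en-3-one | CC[C@H](C)[C@H](O)C(=O)/C=C/[Sn](CCCC)(CCCC)CCCC | intermediate
21 | (3R,4S,5S,E)-3,5-dimethyl-1-(tributylstannyl)hept-1-ene-3,4-diol | CC[C@H](C)[C@H](O)[C@](C)(O)/C=C/[Sn](CCCC)(CCCC)CCCC | intermediate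
22 | (3R,4S,5S,E)-1-iodo-3,5-dimethylhept-1-ene-3,4-diol | CC[C@H](C)[C@H](O)[C@](C)(O)/C=C/I | intermediate
23 | (4S,5R,6S)-4-({[tert-butyl(diphenyl)silyl]oxy}methyl)-3-[(3E,5R,6S,7S)-5,6-dihydroxy-5,7-dimethylnon-3-en-1-yn-1-yl]-5,6-dihydroxy-6-methylcyclohex-2-en-1-one | CC[C@H](C)[C@H](O)[C@](C)(O)/C=C/C#CC1=CC(=O)[C@@](C)(O)[C@H](O)[C@@H]1CO[Si](c1ccccc1)(c1ccccc1)C(C)(C)C | intermediate
24 | (4S,5R,6S)-3-[(3E,5R,6S,7S)-5,6-dihydroxy-5,7-dimethylnon-3-en-1-yn-1-yl]-5,6-dihydroxy-4-(hydroxymethyl)-6-methylcyclohex-2-en-1-one | CC[C@H](C)[C@H](O)[C@](C)(O)/C=C/C#CC1=CC(=O)[C@@](C)(O)[C@H](O)[C@@H]1CO | intermediate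
25 | (7S,8R,8aS)-3-[(1E,3R,4S,5S)-3,4-dihydroxy-3,5-dimethylhept-1-en-1-yl]-7,8-dihydroxy-7-methyl-1,7,8,8a-tetrahydro-6H-isochromen-6-one | CC[C@H](C)[C@H](O)[C@](C)(O)/C=C/C1=CC2=CC(=O)[C@@](C)(O)[C@H](O)[C@@H]2CO1 | target

Total step count: 18. Longest linear sequence: 10 steps (steps 1–5, 9, 10, 11, 17, 18).

Steps most likely to fail

Step 9. The unsymmetrical allyl anion may add through the wrong terminus, the intermediate alkoxide may shift the epoxide (Payne migration) before the second deprotonation, the ring may close in the 5-exo sense at C8, or facial selectivity at C7 may be poor without a tight chelate. Fallback: the two bonds are made in separate operations with the tertiary oxygen capped. Setting out again from 11 and 6, the first-stage adduct is trapped in the flask with Me3SiCl as its trimethylsilyl ether, (2S)-configured epoxy silyl ether F1, and isolated. F1 is then deprotonated (s-BuLi, THF, −78 °C) and cyclised with BF3·OEt2 assistance (Lewis-acid-promoted opening of an epoxide by a sulfur-stabilised carbanion, no free alkoxide present) to the silylated cyclohexene F2. The HgCl2 hydrolysis of step 10, whose aqueous medium also cleaves the tertiary trimethylsilyl ether, brings the material back to the route at 14.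

Step 18. Basic desilylation may epimerise C8a through the extended enolate, or trigger loss of the C8 hydroxyl before the ring closes. Fallback: setting out from 23, the silyl ether is removed under non-basic conditions (HF·pyridine, THF–pyridine) and alcohol 24 is isolated; the pyran ring is then closed by π-acid catalysis (Ph3PAuCl/AgOTf, CH2Cl2, rt; 6-endo-dig hydroalkoxylation of the alkyne), which returns to the route at 25.

Step 15. Facial selectivity at C3′ may erode if the magnesium chelate is not maintained, and conjugate addition to the stannyl enone may compete. Fallback: the order of the two nucleophiles is inverted and Felkin–Anh control replaces chelation. Setting out from 18, MeMgBr gives the hydroxy ketone (3S,4S)-3-hydroxy-4-methylhexan-2-one F3. Silylation (t-BuMe2SiOTf, 2,6-lutidine) gives the bulky silyl ether F4. Addition of (E)-Bu3SnCH=CHLi in THF at −78 °C, anti to the silyloxy group, gives the 3′R carbinol F5. Bu4NF removes the silyl group and returns to the route at 21.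

Further compounds
F1 | step 9 | trimethylsilyl ether of adduct 12, (2S)-2-[(2R,3R)-3-({[tert-butyl(diphenyl)silyl]oxy}methyl)oxiran-2-yl]-3,5-bis(phenylsulfanyl)-7-(trimethylsilyl)-2-[(trimethylsilyl)oxy]hept-4-en-6-yne | C[Si](C)(C)C#CC(Sc1ccccc1)=CC(Sc1ccccc1)[C@@](C)(O[Si](C)(C)C)[C@@H]1O[C@@H]1CO[Si](c1ccccc1)(c1ccccc1)C(C)(C)C
F2 | step 9 | (1R,2S,6S)-6-({[tert-butyl(diphenyl)silyl]oxy}methyl)-2-methyl-3,5-bis(phenylsulfanyl)-5-[(trimethylsilyl)ethynyl]-2-[(trimethylsilyl)oxy]cyclohex-3-en-1-ol, the C7-O-trimethylsilyl ether of 13 | C[Si](C)(C)C#CC1(Sc2ccccc2)C=C(Sc2ccccc2)[C@@](C)(O[Si](C)(C)C)[C@H](O)[C@@H]1CO[Si](c1ccccc1)(c1ccccc1)C(C)(C)C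
F0 | step 18 | none | none
F3 | step 15 | (3S,4S)-3-hydroxy-4-methylhexan-2-one | CC[C@H](C)[C@H](O)C(C)=O
F4 | step 15 | (3S,4S)-3-{[tert-butyl(dimethyl)silyl]oxy}-4-methylhexan-2-one | CC[C@H](C)[C@H](O[Si](C)(C)C(C)(C)C)C(C)=O
F5 | step 15 | (3R,4S,5S,E)-4-{[tert-butyl(dimethyl)silyl]oxy}-3,5-dimethyl-1-(tributylstannyl)hept-1-en-3-ol | CC[C@H](C)[C@H](O[Si](C)(C)C(C)(C)C)[C@](C)(O)/C=C/[Sn](CCCC)(CCCC)CCCC
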